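**Retrosynthetic overview**

1. The target is the linear trimer of (−)-epicatechin 3-O-gallate with two C4β→C8 interflavan bonds. All 21 phenols are carried as benzyl ethers and freed in one final hydrogenolysis, which also removes a temporary bromine cap from C8 of the top unit.
2. Both interflavan bonds are disconnected in one flask, three components around the middle unit. First C4 (ring C) of the top unit is joined to C8 (ring A) of the middle unit by hard activation of a C4–O ether; then C4 of the middle unit is joined to C8 of the bottom unit by soft activation of a C4–S sulfide.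
3. Enabling feature: each C4 of ring C is benzylic to a phloroglucinol-type ring A (O5 ortho and O7 para to C4a), so it ionises easily. C8 of ring A, between O7 and O1, is the most nucleophilic arene CH. The 3-O-galloyl ester sits on the α face next to C4 and leaves only the β face open.
4. No ring is formed in the route: all twelve rings (three A, three B, three C, three galloyl) come intact from (−)-epicatechin and tri-O-benzylgallic acid. The three building blocks 9, 11 and 12 diverge from tetra-O-benzylepicatechin through one C4-oxidised intermediate.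

Key step: step 7

Remark on the chemistry: the target is read from its SMILES as the all-(4β→8) trimer with 2R,3R in every unit and each interflavan bond trans to the neighbouring 3-O-galloyl group. "Top" is the unit with free C8, "middle" the doubly linked unit, "bottom" the unit with the C4 methylene; β is the face opposite to ring B and to the 3-oxygen.

**Route**

Step 1
Reactants: 1 (−)-epicatechin; 2 benzyl bromide
Product: 3 5,7,3',4'-tetra-O-benzyl-(−)-epicatechin (2R,3R, free 3-OH)
Conditions: BnBr, K2CO3, DMF, 0 °C to rt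
Reagents that add atoms: benzyl bromide (2), BrCc1ccccc1
Why: Williamson etherification of the four phenols with a carbonate base should leave the much less acidic secondary 3-OH free; C2 and C3 come unchanged from the chiral pool.

Step 2
Reactants: 3 5,7,3',4'-tetra-O-benzyl-(−)-epicatechin; 4 2-ethoxyethanol
Product: 5 5,7,3',4'-tetra-O-benzyl-4β-(2-ethoxyethoxy)epicatechin (2,3-cis, 3,4-trans, free 3-OH)
Conditions: DDQ, 2-ethoxyethanol, CH2Cl2, rt
Reagents that add atoms: 2-ethoxyethanol (4), CCOCCO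
Why: DDQ abstracts hydride from C4, which is benzylic to the 5,7-dibenzyloxy ring A, and the alcohol captures the cation trans to the 3-OH (oxidative benzylic etherification); the C4 configuration is not critical because C4 is ionised again later.

Step 3
Reactants: 5 5,7,3',4'-tetra-O-benzyl-4β-(2-ethoxyethoxy)epicatechin; 6 3,4,5-tris(benzyloxy)benzoic acid
Product: 7 5,7,3',4'-tetra-O-benzyl-4β-(2-ethoxyethoxy)epicatechin 3-O-(3,4,5-tri-O-benzylgallate)
Conditions: 6, DCC, DMAP, CH2Cl2, rt
Reagents that add atoms: 3,4,5-tris(benzyloxy)benzoic acid (6), OC(=O)c1cc(OCc2ccccc2)c(OCc2ccccc2)c(OCc2ccccc2)c1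
Why: Steglich esterification of the only free hydroxyl under neutral conditions should keep the acid-labile C4 ether and all stereocentres.

Step 4
Reactants: 7 4β-(2-ethoxyethoxy) heptabenzyl epicatechin gallate; 8 N-bromosuccinimide
Product: 9 8-bromo-5,7,3',4'-tetra-O-benzyl-4β-(2-ethoxyethoxy)epicatechin 3-O-(3,4,5-tri-O-benzylgallate) (top unit)
Conditions: NBS, CH2Cl2, −78 to −20 °C
Reagents that add atoms: N-bromosuccinimide (8), O=C1CCC(=O)N1Br
Why: Electrophilic aromatic bromination should occur at C8 of ring A, the most electron-rich and accessible position between O7 and O1 of a 5,7-di-O-benzylflavan, while the benzylated catechol and galloyl rings are much less activated; the bromine caps the only nucleophilic site of the top unit.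

Step 5
Reactants: 7 4β-(2-ethoxyethoxy) heptabenzyl epicatechin gallate; 10 2,6-dimethylbenzenethiol
Product: 11 5,7,3',4'-tetra-O-benzyl-4β-(2,6-dimethylphenylthio)epicatechin 3-O-(3,4,5-tri-O-benzylgallate) (middle unit)
Conditions: 2,6-dimethylbenzenethiol, BF3·OEt2, CH2Cl2, −78 °C
Reagents that add atoms: 2,6-dimethylbenzenethiol (10), Cc1cccc(C)c1S
Why: Lewis acid SN1 exchange at C4 (thioetherification of a flavan-4-yl cation): BF3·OEt2 ionises the C4–O bond, the 3-O-galloyl group shields the α face, and the thiol adds from the β face to give a sulfide that the hard acid does not ionise.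

Step 6
Reactants: 3 5,7,3',4'-tetra-O-benzyl-(−)-epicatechin; 6 3,4,5-tris(benzyloxy)benzoic acid
Product: 12 5,7,3',4'-tetra-O-benzyl-(−)-epicatechin 3-O-(3,4,5-tri-O-benzylgallate) (bottom unit)
Conditions: 6, DCC, DMAP, CH2Cl2, rt
Reagents that add atoms: 3,4,5-tris(benzyloxy)benzoic acid (6), OC(=O)c1cc(OCc2ccccc2)c(OCc2ccccc2)c(OCc2ccccc2)c1
Why: Steglich esterification of the single free 3-OH; no stereocentre is touched.

Step 7
Reactants: 9 bromo-capped top unit; 11 middle unit 4β-sulfide; 12 bottom unit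
Product: 14 8-bromo-henicosa-O-benzyl procyanidin C1 3,3,3-tri-O-gallate (protected trimer), via bromo-capped dimer 4β-sulfide 13 (not isolated)
Conditions: equimolar 9 and 11, BF3·OEt2, 4 Å MS, CH2Cl2, −78 to −40 °C; then 12 (1.5 equiv), NIS added last in portions, −78 to −30 °C; aq. Na2S2O3/NaHCO3
Reagents that add atoms: none
Why: Stage a is a Friedel–Crafts-type arylation of a flavan-4-yl cation: BF3·OEt2 ionises only the C4–O ether of 9 (the aryl sulfide of 11 is inert to the hard acid and its two ortho methyl groups keep sulfur from capturing the cation), and the cation, stabilised by O5 and O7 of ring A through C4a, is attacked by C8 of 11 to form the C4(top)–C8(middle) bond of 13. Stage b is the soft counterpart: NIS iodinates the sulfur of 13, the sulfenyl iodide leaves, and the new middle-unit cation is arylated by C8 of 12; the closest known reaction type is the orthogonal hard/soft activation of flavan C4 ethers and C4 thioethers with C8 bromine capping used for procyanidin oligomers, here run in one flask. No ring is closed. Both new stereocentres (C4 of the top unit and C4 of the middle unit) are substrate-controlled: the 3-O-galloyl carbonyl on the α face bridges to the cation (anchimeric assistance) and the α-oriented ring B shields the same face, so the arene should enter from the β face, 3,4-trans. The step needs chemoselectivity (O versus S leaving group), regioselectivity (C8 versus C6) and freedom from oligomerisation; these are secured by the hard/soft pair, by the higher nucleophilicity and lower hindrance of C8, and by the bromine at C8 of 9 together with the absence of a leaving group in 12, which leave each cation a single competent partner.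

Step 8
Reactants: 14 protected trimer
Product: 15 Procyanidin C1 3,3,3-tri-O-gallate
Conditions: H2 (1 atm), Pd(OH)2/C, Et3N (1.1 equiv), THF/MeOH/H2O, rt
Reagents that add atoms: none
Why: Hydrogenolysis over Pd(OH)2/C should cleave all 21 benzyl ethers and the C8–Br bond in one operation, Et3N taking up the HBr; the gallate esters, the interflavan bonds and all stereocentres are not affected.

**Compound list**

1 | (−)-epicatechin, (2R,3R) | O[C@@H]1Cc2c(O)cc(O)cc2O[C@@H]1c1ccc(O)c(O)c1 | starting material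
2 | benzyl bromide | BrCc1ccccc1 | starting material
3 | 5,7,3',4'-tetra-O-benzyl-(−)-epicatechin | O[C@@H]1Cc2c(OCc3ccccc3)cc(OCc3ccccc3)cc2O[C@@H]1c1ccc(OCc2ccccc2)c(OCc2ccccc2)c1 | intermediate
4 | 2-ethoxyethanol | CCOCCO | starting material
5 | 5,7,3',4'-tetra-O-benzyl-4β-(2-ethoxyethoxy)epicatechin | CCOCCO[C@H]1c2c(OCc3ccccc3)cc(OCc3ccccc3)cc2O[C@H](c2ccc(OCc3ccccc3)c(OCc3ccccc3)c2)[C@@H]1O | intermediate
6 | 3,4,5-tris(benzyloxy)benzoic acid | OC(=O)c1cc(OCc2ccccc2)c(OCc2ccccc2)c(OCc2ccccc2)c1 | starting material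
7 | 5,7,3',4'-tetra-O-benzyl-4β-(2-ethoxyethoxy)epicatechin 3-O-(3,4,5-tri-O-benzylgallate) | CCOCCO[C@H]1c2c(OCc3ccccc3)cc(OCc3ccccc3)cc2O[C@H](c2ccc(OCc3ccccc3)c(OCc3ccccc3)c2)[C@@H]1OC(=O)c1cc(OCc2ccccc2)c(OCc2ccccc2)c(OCc2ccccc2)c1 | intermediate
8 | N-bromosuccinimide | O=C1CCC(=O)N1Br | starting material
9 | 8-bromo-5,7,3',4'-tetra-O-benzyl-4β-(2-ethoxyethoxy)epicatechin 3-O-(3,4,5-tri-O-benzylgallate), top unit | CCOCCO[C@H]1c2c(OCc3ccccc3)cc(OCc3ccccc3)c(Br)c2O[C@H](c2ccc(OCc3ccccc3)c(OCc3ccccc3)c2)[C@@H]1OC(=O)c1cc(OCc2ccccc2)c(OCc2ccccc2)c(OCc2ccccc2)c1 | intermediate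
10 | 2,6-dimethylbenzenethiol | Cc1cccc(C)c1S | starting material
11 | 5,7,3',4'-tetra-O-benzyl-4β-(2,6-dimethylphenylthio)epicatechin 3-O-(3,4,5-tri-O-benzylgallate), middle unit | Cc1cccc(C)c1S[C@H]1c2c(OCc3ccccc3)cc(OCc3ccccc3)cc2O[C@H](c2ccc(OCc3ccccc3)c(OCc3ccccc3)c2)[C@@H]1OC(=O)c1cc(OCc2ccccc2)c(OCc2ccccc2)c(OCc2ccccc2)c1 | intermediate
12 | 5,7,3',4'-tetra-O-benzyl-(−)-epicatechin 3-O-(3,4,5-tri-O-benzylgallate), bottom unit | O=C(O[C@@H]1Cc2c(OCc3ccccc3)cc(OCc3ccccc3)cc2O[C@@H]1c1ccc(OCc2ccccc2)c(OCc2ccccc2)c1)c1cc(OCc2ccccc2)c(OCc2ccccc2)c(OCc2ccccc2)c1 | intermediate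
13 | bromo-capped dimer 4β-sulfide: 8-bromo top unit linked (4β→8) to the middle unit, which keeps its 4β-(2,6-dimethylphenylthio) group; 14 benzyl ethers, two tribenzylgalloyl esters | Cc1cccc(C)c1S[C@H]1c2c(OCc3ccccc3)cc(OCc3ccccc3)c([C@H]3c4c(OCc5ccccc5)cc(OCc5ccccc5)c(Br)c4O[C@H](c4ccc(OCc5ccccc5)c(OCc5ccccc5)c4)[C@@H]3OC(=O)c3cc(OCc4ccccc4)c(OCc4ccccc4)c(OCc4ccccc4)c3)c2O[C@H](c2ccc(OCc3ccccc3)c(OCc3ccccc3)c2)[C@@H]1OC(=O)c1cc(OCc2ccccc2)c(OCc2ccccc2)c(OCc2ccccc2)c1 | intermediate
14 | 8-bromo-henicosa-O-benzyl procyanidin C1 3,3,3-tri-O-gallate (bromine at C8 of the top unit, both interflavan bonds 4β→8) | O=C(O[C@@H]1[C@@H](c2c(OCc4ccccc4)cc(OCc4ccccc4)c3c2O[C@H](c2ccc(OCc4ccccc4)c(OCc4ccccc4)c2)[C@H](OC(=O)c2cc(OCc4ccccc4)c(OCc4ccccc4)c(OCc4ccccc4)c2)C3)c2c(OCc3ccccc3)cc(OCc3ccccc3)c([C@H]3c4c(OCc5ccccc5)cc(OCc5ccccc5)c(Br)c4O[C@H](c4ccc(OCc5ccccc5)c(OCc5ccccc5)c4)[C@@H]3OC(=O)c3cc(OCc4ccccc4)c(OCc4ccccc4)c(OCc4ccccc4)c3)c2O[C@@H]1c1ccc(OCc2ccccc2)c(OCc2ccccc2)c1)c1cc(OCc2ccccc2)c(OCc2ccccc2)c(OCc2ccccc2)c1 | intermediate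
15 | Procyanidin C1 3,3,3-tri-O-gallate | O=C(O[C@@H]1[C@@H](c2c(O)cc(O)c3c2O[C@H](c2ccc(O)c(O)c2)[C@H](OC(=O)c2cc(O)c(O)c(O)c2)C3)c2c(O)cc(O)c([C@H]3c4c(O)cc(O)cc4O[C@H](c4ccc(O)c(O)c4)[C@@H]3OC(=O)c3cc(O)c(O)c(O)c3)c2O[C@@H]1c1ccc(O)c(O)c1)c1cc(O)c(O)c(O)c1 | target

**Count**

Total steps: 8. Longest linear sequence: 6 steps (1 → 3 → 5 → 7 → 9 or 11 → 14 → 15).

**Steps most likely to fail**

Step 7. The hard/soft orthogonality may break down: the arylthio group may ionise or transfer between units in stage a, or NIS may iodinate ring A of 12 instead of activating sulfur in stage b. Either process would give mixed oligomers. The fallback builds the two bonds in separate, isolated operations using only hard activation, and makes the C4(top)–C8(middle) bond last. It sets out from 7 and 12: Me3SiOTf (catalytic), CH2Cl2, −78 °C, with 12 in excess, should give the dimeric nucleophile tetradeca-O-benzyl procyanidin B2 3,3'-di-O-gallate F1 (middle and bottom units, free C8 on the middle unit). F1 is then condensed with the bromo-capped electrophile 9 under the same conditions; the bromine cap excludes over-extension. This comes back to the route at 14.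

Step 4. Bromination may occur partly at C6, or adventitious HBr may ionise the C4 ether. The fallback places the bromine before the C4 oxidation, on the substrate for which C8 selectivity is best established. It sets out from 3: NBS, CH2Cl2, −78 °C, should give 8-bromo-5,7,3',4'-tetra-O-benzylepicatechin F2. DDQ with 2-ethoxyethanol in CH2Cl2 then gives 8-bromo-5,7,3',4'-tetra-O-benzyl-4β-(2-ethoxyethoxy)epicatechin F3, and Steglich esterification with 6 (DCC, DMAP) comes back to the route at 9.

Step 8. The hydrogenolysis may stall through bromide poisoning of the catalyst and leave partly benzylated mixtures, or the amine base may cause acyl migration or oxidation of the free polyphenol. The fallback separates the two reductions. It sets out from 14: Bu3SnH, AIBN, toluene, 90 °C (radical hydrodebromination) should give henicosa-O-benzyl procyanidin C1 3,3,3-tri-O-gallate F4. Base-free hydrogenolysis (H2, Pd(OH)2/C, THF/MeOH/H2O) then comes back to the route at 15.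

**Further compounds**

F1 | step 7 | tetradeca-O-benzyl procyanidin B2 3,3'-di-O-gallate (middle–bottom dimer, free C8 on the upper unit) | O=C(O[C@@H]1[C@@H](c2c(OCc4ccccc4)cc(OCc4ccccc4)c3c2O[C@H](c2ccc(OCc4ccccc4)c(OCc4ccccc4)c2)[C@H](OC(=O)c2cc(OCc4ccccc4)c(OCc4ccccc4)c(OCc4ccccc4)c2)C3)c2c(OCc3ccccc3)cc(OCc3ccccc3)cc2O[C@@H]1c1ccc(OCc2ccccc2)c(OCc2ccccc2)c1)c1cc(OCc2ccccc2)c(OCc2ccccc2)c(OCc2ccccc2)c1
F2 | step 4 | 8-bromo-5,7,3',4'-tetra-O-benzyl-(−)-epicatechin | O[C@@H]1Cc2c(OCc3ccccc3)cc(OCc3ccccc3)c(Br)c2O[C@@H]1c1ccc(OCc2ccccc2)c(OCc2ccccc2)c1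
F3 | step 4 | 8-bromo-5,7,3',4'-tetra-O-benzyl-4β-(2-ethoxyethoxy)epicatechin | CCOCCO[C@H]1c2c(OCc3ccccc3)cc(OCc3ccccc3)c(Br)c2O[C@H](c2ccc(OCc3ccccc3)c(OCc3ccccc3)c2)[C@@H]1O
F4 | step 8 | henicosa-O-benzyl procyanidin C1 3,3,3-tri-O-gallate | O=C(O[C@@H]1[C@@H](c2c(OCc4ccccc4)cc(OCc4ccccc4)c3c2O[C@H](c2ccc(OCc4ccccc4)c(OCc4ccccc4)c2)[C@H](OC(=O)c2cc(OCc4ccccc4)c(OCc4ccccc4)c(OCc4ccccc4)c2)C3)c2c(OCc3ccccc3)cc(OCc3ccccc3)c([C@H]3c4c(OCc5ccccc5)cc(OCc5ccccc5)cc4O[C@H](c4ccc(OCc5ccccc5)c(OCc5ccccc5)c4)[C@@H]3OC(=O)c3cc(OCc4ccccc4)c(OCc4ccccc4)c(OCc4ccccc4)c3)c2O[C@@H]1c1ccc(OCc2ccccc2)c(OCc2ccccc2)c1)c1cc(OCc2ccccc2)c(OCc2ccccc2)c(OCc2ccccc2)c1
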